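**Retrosynthetic overview**

1. Labels: ring B carbons are B1 (diaryl ether O), B2 (H), B3 (OH), B4 (pyran O), B5 (pyran CH=), B6 (ester O). Ring A carbons are named by origin: C3 (carries the lactone C=O), C4 (OH), C5 (pyran CH=) and C6 (pyran O) keep their 2-pyranone locants, and Cα (diaryl ether O) and Cβ (prenyl) are the two carbons of an alkyne.
2. Feature and key cut: hexasubstituted ring A is C3–C6 of a 2-pyranone with oxygen at C4 and C6 and the acyl group at C3, plus the two carbons of an aryl ynol ether. The ester B6–O–CO–C3 and the ether B1–O–Cα already tie both halves to ring B, so cutting C3–Cα and C6–Cβ (retro-Diels–Alder, CO2 put back) opens ring A and the seven-membered dioxepinone together.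
3. The cycloaddition precursor is the ester of a 4,6-dialkoxy-2-oxopyran-3-carboxylate (from the malonyl dichloride dimer) with a ring B phenol that already carries the ynol ether; the ester bond is made last.
4. Ring B comes from 2,4,5-trihydroxybenzaldehyde. The catechol oxygens at B6 and B1 are told apart by keeping B6 as the formyl carbon while B1–OH is turned into a dichlorovinyl ether (the later ynol ether); Baeyer–Villiger oxidation then delivers B6–O.
5. Ring order: ring B pyran (step 6), pyranone (step 8), ring A plus dioxepinone (step 13), ring A pyran (step 16); both methoxymethyl ethers are removed last.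

Key step: step 13

Remark: the target has no stereocentre. Descriptors are needed only for the (E)-dichlorovinyl ethers (set in step 3) and for the transient bridged lactone of step 13, which would form as a racemate (one enantiomer is written).

**Route**

Step 1
Reactants: 1 2,4,5-trihydroxybenzaldehyde
Product: 2 2,5-dihydroxy-4-(methoxymethoxy)benzaldehyde
Conditions: MOMCl (1.05 equiv), K2CO3 (1.0 equiv), acetone, 0 °C → rt, argon
Reagents that add atoms: chloromethyl methyl ether (MOMCl), COCCl
Why: Williamson-type O-alkylation under weak base should take the 4-hydroxyl, the most acidic phenol because it is para to the formyl group, while the 2-hydroxyl is hydrogen-bonded to the aldehyde and the 5-hydroxyl is the least acidic.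

Step 2
Reactants: 2 2,5-dihydroxy-4-(methoxymethoxy)benzaldehyde; 3 3-chloro-3-methylbut-1-yne
Product: 4 2-hydroxy-4-(methoxymethoxy)-5-[(2-methylbut-3-yn-2-yl)oxy]benzaldehyde
Conditions: K2CO3, KI, CuI (cat.), acetone, 55 °C, argon
Reagents that add atoms: none
Why: Copper-catalysed O-alkylation with a tertiary propargylic chloride should occur at the free 5-hydroxyl (B4–O) and spare the chelated 2-hydroxyl, as in selective 5-O-alkylations of 2,5-dihydroxybenzaldehydes.

Step 3
Reactants: 4 2-hydroxy-4-(methoxymethoxy)-5-[(2-methylbut-3-yn-2-yl)oxy]benzaldehyde; 5 trichloroethylene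
Product: 6 2-{[(E)-1,2-dichloroethenyl]oxy}-4-(methoxymethoxy)-5-[(2-methylbut-3-yn-2-yl)oxy]benzaldehyde
Conditions: K2CO3, DMF, 70 °C
Reagents that add atoms: none
Why: Base-mediated vinylation of phenols with trichloroethylene (elimination to dichloroacetylene in the flask, then anti addition of the phenoxide) is the standard route to aryl (E)-1,2-dichlorovinyl ethers, and here it marks B1–O while B6 is still a carbon substituent.

Step 4
Reactants: 6 2-{[(E)-1,2-dichloroethenyl]oxy}-4-(methoxymethoxy)-5-[(2-methylbut-3-yn-2-yl)oxy]benzaldehyde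
Product: 8 2-{[(E)-1,2-dichloroethenyl]oxy}-4-(methoxymethoxy)-5-[(2-methylbut-3-yn-2-yl)oxy]phenol, via aryl formate 7 (not isolated)
Conditions: mCPBA, CH2Cl2, 0 °C → rt; aq. NaHCO3 wash; then K2CO3 (cat.), MeOH, 0 °C
Reagents that add atoms: 3-chloroperoxybenzoic acid (mCPBA), O=C(OO)c1cccc(Cl)c1
Why: Baeyer–Villiger (Dakin-type) oxidation of an aldehyde ortho and para to oxygen donors should migrate the aryl group to give the formate, which methanolysis cleaves; it is placed before any chromene or ynol ether exists, and the chlorinated enol ether and terminal alkyne are poor substrates for the peracid.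

Step 5
Reactants: 8 2-{[(E)-1,2-dichloroethenyl]oxy}-4-(methoxymethoxy)-5-[(2-methylbut-3-yn-2-yl)oxy]phenol
Product: 9 tert-butyl(2-{[(E)-1,2-dichloroethenyl]oxy}-4-(methoxymethoxy)-5-[(2-methylbut-3-yn-2-yl)oxy]phenoxy)dimethylsilane
Conditions: TBSCl, imidazole, DMF, rt
Reagents that add atoms: tert-butyldimethylsilyl chloride (TBSCl), CC(C)(C)[Si](C)(C)Cl
Why: Standard phenol silylation; the silyl group cannot scramble between B6–O and B1–O because B1–O is already etherified, and it keeps the B6 oxygen out of the next step.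

Step 6
Reactants: 9 tert-butyl(2-{[(E)-1,2-dichloroethenyl]oxy}-4-(methoxymethoxy)-5-[(2-methylbut-3-yn-2-yl)oxy]phenoxy)dimethylsilane
Product: 10 tert-butyl[(6-{[(E)-1,2-dichloroethenyl]oxy}-8-(methoxymethoxy)-2,2-dimethyl-2H-chromen-5-yl)oxy]dimethylsilane
Conditions: o-xylene, 140 °C
Reagents that add atoms: none
Why: Aryl propargyl ether Claisen rearrangement to the only free ortho carbon (B5), followed by enolisation, 1,5-hydrogen shift and oxa-6π electrocyclisation, is the standard route to 2,2-dimethylchromenes, and with B6–O silylated only the B4 oxygen can close the pyran.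

Step 7
Reactants: 10 tert-butyl[(6-{[(E)-1,2-dichloroethenyl]oxy}-8-(methoxymethoxy)-2,2-dimethyl-2H-chromen-5-yl)oxy]dimethylsilane; 11 1-bromo-3-methylbut-2-ene
Product: 13 tert-butyl({8-(methoxymethoxy)-2,2-dimethyl-6-[(5-methylhex-4-en-1-yn-1-yl)oxy]-2H-chromen-5-yl}oxy)dimethylsilane, via lithium acetylide 12 (not isolated)
Conditions: n-BuLi (2.2 equiv), THF, −78 → −40 °C; then CuBr·SMe2 (10 mol%), 11, −40 → 0 °C
Reagents that add atoms: none
Why: Two equivalents of n-BuLi convert an (E)-1,2-dichlorovinyl ether into the lithium alkynyl ether by elimination and lithium–halogen exchange (the established ynol ether synthesis), and copper-catalysed alkylation of the acetylide with a prenyl halide should occur at the primary carbon to give the skipped enyne.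

Step 8
Reactants: 14 malonyl dichloride (two molecules)
Product: 15 6-chloro-4-hydroxy-2-oxo-2H-pyran-3-carbonyl chloride
Conditions: neat, 20–25 °C, 7 d, dry N2 sweep
Reagents that add atoms: malonyl dichloride (second molecule), O=C(Cl)CC(=O)Cl
Why: Two molecules of malonyl dichloride are known to self-condense on standing with loss of two HCl (C-acylation of one molecule by the other, by way of (chlorocarbonyl)ketene, then ring closure through the enol oxygen of the remaining acid chloride) to give this pyranone acid chloride, the chloro analogue of dehydroacetic acid.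

Step 9
Reactants: 15 6-chloro-4-hydroxy-2-oxo-2H-pyran-3-carbonyl chloride
Product: 17 prop-2-en-1-yl 6-chloro-4-(methoxymethoxy)-2-oxo-2H-pyran-3-carboxylate, via hydroxy ester 16 (not isolated)
Conditions: allyl alcohol (1.0 equiv), CH2Cl2, 0 °C; then i-Pr2NEt (2.2 equiv), MOMCl, 0 °C → rt
Reagents that add atoms: prop-2-en-1-ol (allyl alcohol), C=CCO; chloromethyl methyl ether (MOMCl), COCCl
Why: The acyl chloride is far more reactive than the vinylogous C6 chloride and is esterified first, and the acidic 4-hydroxyl of the resulting 3-acyl-4-hydroxypyranone is then O-alkylated by the hard electrophile MOMCl (Williamson-type enol etherification).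

Step 10
Reactants: 17 prop-2-en-1-yl 6-chloro-4-(methoxymethoxy)-2-oxo-2H-pyran-3-carboxylate; 18 4-methoxybenzyl alcohol
Product: 19 prop-2-en-1-yl 4-(methoxymethoxy)-6-[(4-methoxyphenyl)methoxy]-2-oxo-2H-pyran-3-carboxylate
Conditions: Ag2O (0.6 equiv), 4 Å MS, CH2Cl2, rt, dark
Reagents that add atoms: none
Why: The C6 chloride is a doubly vinylogous acyl chloride, and silver-assisted alcoholysis (nucleophilic vinylic substitution by addition–elimination with Koenigs–Knorr-like halide abstraction) should replace it at C6, the silver ion steering the alcohol to the carbon that loses chloride and away from the lactone carbonyl.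

Step 11
Reactants: 19 prop-2-en-1-yl 4-(methoxymethoxy)-6-[(4-methoxyphenyl)methoxy]-2-oxo-2H-pyran-3-carboxylate
Product: 20 potassium 4-(methoxymethoxy)-6-[(4-methoxyphenyl)methoxy]-2-oxo-2H-pyran-3-carboxylate
Conditions: Pd(PPh3)4 (3 mol%), PPh3, potassium 2-ethylhexanoate (1.05 equiv), EtOAc/CH2Cl2, rt
Reagents that add atoms: potassium 2-ethylhexanoate, CCCCC(CC)C(=O)[O-].[K+]
Why: Tsuji–Trost allyl transfer to 2-ethylhexanoate is neutral and non-nucleophilic toward the pyranone and precipitates the product as its potassium salt, so the acid-labile enol ethers never meet a free carboxylic acid.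

Step 12
Reactants: 13 tert-butyl({8-(methoxymethoxy)-2,2-dimethyl-6-[(5-methylhex-4-en-1-yn-1-yl)oxy]-2H-chromen-5-yl}oxy)dimethylsilane; 20 potassium 4-(methoxymethoxy)-6-[(4-methoxyphenyl)methoxy]-2-oxo-2H-pyran-3-carboxylate
Product: 23 8-(methoxymethoxy)-2,2-dimethyl-6-[(5-methylhex-4-en-1-yn-1-yl)oxy]-2H-chromen-5-yl 4-(methoxymethoxy)-6-[(4-methoxyphenyl)methoxy]-2-oxo-2H-pyran-3-carboxylate, via acid chloride 21 (not isolated), via ammonium phenoxide 22 (not isolated)
Conditions: 20, (COCl)2 (1.0 equiv), CH2Cl2, 0 °C; 13, Bu4N[Ph3SiF2] (1.05 equiv), THF, −40 °C; combine, −40 → 0 °C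
Reagents that add atoms: none
Why: Fluoride cleaves the aryl silyl ether to a naked phenoxide that is acylated at once by the acid chloride made acid-free from the carboxylate salt and oxalyl chloride (standard phenoxide acylation), so neither a carboxylic acid nor a free ortho-phenol is left beside the ynol ether.

Step 13
Reactants: 23 8-(methoxymethoxy)-2,2-dimethyl-6-[(5-methylhex-4-en-1-yn-1-yl)oxy]-2H-chromen-5-yl 4-(methoxymethoxy)-6-[(4-methoxyphenyl)methoxy]-2-oxo-2H-pyran-3-carboxylate
Product: 25 depsidone with Cβ prenyl / C6 (4-methoxyphenyl)methoxy / C5 H / C4 methoxymethoxy / B3 methoxymethoxy / ring B pyran, via bridged lactone 24 (not isolated)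
Conditions: o-xylene (0.005 M), 2,6-di-tert-butyl-4-methylpyridine (0.2 equiv), BHT (cat.), 140 °C
Reagents that add atoms: none
Why: Proposed new method: the electron-rich aryl ynol ether and the 2-pyranone, made electron-poor by its C3 ester and lactone carbonyl, should undergo an intramolecular inverse-electron-demand Diels–Alder reaction across pyranone C3 and C6 to give bridged lactone 24, which loses CO2 by retro-[4+2] and aromatises; the closest known reaction type is the Diels–Alder/decarboxylation of 2-oxopyran-3-carboxylates with electron-rich alkynes, run intermolecularly or through short tethers, whereas a diaryl ether–ester tether that stays in the product as a ring has not been used. Ring A is closed by the [4+2] event itself (bonds C3–Cα and C6–Cβ) and becomes aromatic on extrusion of CO2; the seven-membered dioxepinone is closed in the same event by the C3–Cα bond, in the fused mode, because the five-atom tether C(=O)–O–B6–B1–O joins the diene terminus C3 to the oxygen-bearing alkyne carbon. No stereocentre remains in 25; the two bridgeheads of 24 are locked relative to each other by the bicycle and vanish on decarboxylation. The step needs regioselectivity (Cβ to C6, Cα to C3), which the tether enforces and the polarisation supports, since the nucleophilic prenyl-bearing carbon of the ynol ether meets the most electrophilic diene terminus; it needs cyclisation to beat oligomerisation, which high dilution secures, and it needs the ynol ether to survive heating, which is plausible because an aryl ynol ether has no hydrogen for retro-ene loss to a ketene and the hindered pyridine scavenges acid. The main barrier is rotation of the aryl ester into its s-cis conformer and out of the pyranone plane, which is why 140 °C is proposed.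

Step 14
Reactants: 25 depsidone with C6 (4-methoxyphenyl)methoxy / C4 methoxymethoxy / B3 methoxymethoxy
Product: 26 depsidone with free C6 hydroxyl / C4 methoxymethoxy / B3 methoxymethoxy
Conditions: DDQ (1.2 equiv), CH2Cl2/pH 7 buffer (10:1), 0 °C
Reagents that add atoms: none
Why: Oxidative cleavage of a 4-methoxybenzyl ether by DDQ (hydride abstraction, then hydrolysis of the oxocarbenium ion) is orthogonal to methoxymethyl ethers, and cold, buffered conditions with little excess oxidant should spare the chromene and keep the freed C6 phenol from oxidative closure onto the neighbouring prenyl group.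

Step 15
Reactants: 26 depsidone with free C6 hydroxyl; 3 3-chloro-3-methylbut-1-yne
Product: 27 depsidone with C6 (2-methylbut-3-yn-2-yl)oxy / C4 methoxymethoxy / B3 methoxymethoxy
Conditions: K2CO3, KI, CuI (cat.), acetone, 55 °C
Reagents that add atoms: none
Why: Copper-catalysed O-alkylation of the only free phenol with the tertiary propargylic chloride, as in step 2.

Step 16
Reactants: 27 depsidone with C6 (2-methylbut-3-yn-2-yl)oxy
Product: 28 Garcinisidone C bis(methoxymethyl) ether (at the C4 and B3 oxygens)
Conditions: o-xylene, 140 °C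
Reagents that add atoms: none
Why: Propargyl aryl ether Claisen rearrangement to C5, the only unsubstituted ortho position (Cβ carries the prenyl group), followed by 1,5-hydrogen shift and oxa-6π electrocyclisation, closes the ring A pyran.

Step 17
Reactants: 28 Garcinisidone C bis(methoxymethyl) ether
Product: 29 Garcinisidone C
Conditions: 3 M aq HCl, i-PrOH/THF, 45 °C
Reagents that add atoms: none
Why: Acid hydrolysis of the two aryl methoxymethyl acetals; no phenol is ortho to the prenyl group (its neighbours are the pyran oxygen carbon C6 and the diaryl ether carbon Cα), so acid-induced chroman formation cannot occur, and the hindered lactone should survive in a secondary-alcohol medium.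

**Compound list**

1 | 2,4,5-trihydroxybenzaldehyde | O=Cc1cc(O)c(O)cc1O | starting material
2 | 2,5-dihydroxy-4-(methoxymethoxy)benzaldehyde | O=Cc1cc(O)c(OCOC)cc1O | intermediate
3 | 3-chloro-3-methylbut-1-yne | C#CC(C)(C)Cl | starting material
4 | 2-hydroxy-4-(methoxymethoxy)-5-[(2-methylbut-3-yn-2-yl)oxy]benzaldehyde | O=Cc1cc(OC(C)(C)C#C)c(OCOC)cc1O | intermediate
5 | trichloroethylene | ClC=C(Cl)Cl | starting material
6 | 2-{[(E)-1,2-dichloroethenyl]oxy}-4-(methoxymethoxy)-5-[(2-methylbut-3-yn-2-yl)oxy]benzaldehyde | O=Cc1cc(OC(C)(C)C#C)c(OCOC)cc1O/C(Cl)=C\Cl | intermediate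
7 | 2-{[(E)-1,2-dichloroethenyl]oxy}-4-(methoxymethoxy)-5-[(2-methylbut-3-yn-2-yl)oxy]phenyl formate (not isolated) | O=COc1cc(OC(C)(C)C#C)c(OCOC)cc1O/C(Cl)=C\Cl | intermediate
8 | 2-{[(E)-1,2-dichloroethenyl]oxy}-4-(methoxymethoxy)-5-[(2-methylbut-3-yn-2-yl)oxy]phenol | Oc1cc(OC(C)(C)C#C)c(OCOC)cc1O/C(Cl)=C\Cl | intermediate
9 | tert-butyl(2-{[(E)-1,2-dichloroethenyl]oxy}-4-(methoxymethoxy)-5-[(2-methylbut-3-yn-2-yl)oxy]phenoxy)dimethylsilane | CC(C)(C)[Si](C)(C)Oc1cc(OC(C)(C)C#C)c(OCOC)cc1O/C(Cl)=C\Cl | intermediate
10 | tert-butyl[(6-{[(E)-1,2-dichloroethenyl]oxy}-8-(methoxymethoxy)-2,2-dimethyl-2H-chromen-5-yl)oxy]dimethylsilane | CC(C)(C)[Si](C)(C)Oc1c(O/C(Cl)=C\Cl)cc(OCOC)c2OC(C)(C)C=Cc12 | intermediate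
11 | 1-bromo-3-methylbut-2-ene (prenyl bromide) | CC(C)=CCBr | starting material
12 | ({5-[(tert-butyldimethylsilyl)oxy]-8-(methoxymethoxy)-2,2-dimethyl-2H-chromen-6-yl}oxy)ethynyllithium (not isolated) | [Li]C#COc1cc(OCOC)c2OC(C)(C)C=Cc2c1O[Si](C)(C)C(C)(C)C | intermediate
13 | tert-butyl({8-(methoxymethoxy)-2,2-dimethyl-6-[(5-methylhex-4-en-1-yn-1-yl)oxy]-2H-chromen-5-yl}oxy)dimethylsilane | CC(C)=CCC#COc1cc(OCOC)c2OC(C)(C)C=Cc2c1O[Si](C)(C)C(C)(C)C | intermediate
14 | malonyl dichloride | O=C(Cl)CC(=O)Cl | starting material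
15 | 6-chloro-4-hydroxy-2-oxo-2H-pyran-3-carbonyl chloride | O=C(Cl)C1=C(O)C=C(Cl)OC1=O | intermediate
16 | prop-2-en-1-yl 6-chloro-4-hydroxy-2-oxo-2H-pyran-3-carboxylate (not isolated) | C=CCOC(=O)C1=C(O)C=C(Cl)OC1=O | intermediate
17 | prop-2-en-1-yl 6-chloro-4-(methoxymethoxy)-2-oxo-2H-pyran-3-carboxylate | C=CCOC(=O)C1=C(OCOC)C=C(Cl)OC1=O | intermediate
18 | 4-methoxybenzyl alcohol | COc1ccc(CO)cc1 | starting material
19 | prop-2-en-1-yl 4-(methoxymethoxy)-6-[(4-methoxyphenyl)methoxy]-2-oxo-2H-pyran-3-carboxylate | C=CCOC(=O)C1=C(OCOC)C=C(OCc2ccc(OC)cc2)OC1=O | intermediate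
20 | potassium 4-(methoxymethoxy)-6-[(4-methoxyphenyl)methoxy]-2-oxo-2H-pyran-3-carboxylate | [K+].[O-]C(=O)C1=C(OCOC)C=C(OCc2ccc(OC)cc2)OC1=O | intermediate
21 | 4-(methoxymethoxy)-6-[(4-methoxyphenyl)methoxy]-2-oxo-2H-pyran-3-carbonyl chloride (not isolated) | O=C(Cl)C1=C(OCOC)C=C(OCc2ccc(OC)cc2)OC1=O | intermediate
22 | tetrabutylammonium 8-(methoxymethoxy)-2,2-dimethyl-6-[(5-methylhex-4-en-1-yn-1-yl)oxy]-2H-chromen-5-olate (not isolated) | CCCC[N+](CCCC)(CCCC)CCCC.[O-]c1c(OC#CCC=C(C)C)cc(OCOC)c2OC(C)(C)C=Cc12 | intermediate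
23 | 8-(methoxymethoxy)-2,2-dimethyl-6-[(5-methylhex-4-en-1-yn-1-yl)oxy]-2H-chromen-5-yl 4-(methoxymethoxy)-6-[(4-methoxyphenyl)methoxy]-2-oxo-2H-pyran-3-carboxylate | COc1ccc(COC2=CC(OCOC)=C(C(=O)Oc3c(OC#CCC=C(C)C)cc(OCOC)c4OC(C)(C)C=Cc34)C(=O)O2)cc1 | intermediate
24 | bridged lactone: 2-oxabicyclo[2.2.2]octa-5,7-dien-3-one in which pyranone C3 is bonded to the oxygen-bearing alkyne carbon and C6 to the prenyl-bearing alkyne carbon of 23, the dioxepinone already closed; racemic, one enantiomer written (not isolated) | COc1ccc(CO[C@@]23C=C(OCOC)[C@]4(C(=O)O2)C(=O)Oc5c(OC4=C3CC=C(C)C)cc(OCOC)c6OC(C)(C)C=Cc56)cc1 | intermediate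
25 | depsidone (dibenzo[b,e][1,4]dioxepin-11-one core): ring A with prenyl at Cβ, (4-methoxyphenyl)methoxy at C6, H at C5, methoxymethoxy at C4; ring B with methoxymethoxy at B3 and a 2,2-dimethyl-2H-pyran fused at B4 (O) and B5 (CH=) | CC(C)=CCc1c(OCc2ccc(OC)cc2)cc(OCOC)c2c1Oc1cc(OCOC)c3OC(C)(C)C=Cc3c1OC2=O | intermediate
26 | as 25 but with a free hydroxyl at C6 | CC(C)=CCc1c(O)cc(OCOC)c2c1Oc1cc(OCOC)c3OC(C)(C)C=Cc3c1OC2=O | intermediate
27 | as 25 but with (2-methylbut-3-yn-2-yl)oxy at C6 | CC(C)=CCc1c(OC(C)(C)C#C)cc(OCOC)c2c1Oc1cc(OCOC)c3OC(C)(C)C=Cc3c1OC2=O | intermediate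
28 | Garcinisidone C bis(methoxymethyl) ether (at the C4 and B3 oxygens) | CC(C)=CCc1c2c(c(OCOC)c3c1Oc1cc(OCOC)c4c(c1OC3=O)C=CC(C)(C)O4)C=CC(C)(C)O2 | intermediate
29 | Garcinisidone C | CC(C)=CCc1c2c(c(O)c3c1Oc1cc(O)c4c(c1OC3=O)C=CC(C)(C)O4)C=CC(C)(C)O2 | target

**Step count**

Total: 17 steps. Longest linear sequence: 13 steps (steps 1–7, then 12–17); the pyranone branch is steps 8–11.

**Steps most likely to fail**

Step 13 (key step). The aryl ester may not reach the twisted s-cis conformer below the temperature at which the ynol ether or the enol ether groups of the pyranone break down, or the dialkoxy-substituted pyranone may be too electron-rich, so that oligomerisation or loss of the 4-methoxybenzyl group outruns cycloaddition. Fallback, from 19 and 13, returning at 25: allyl ester 19 and ynol ether 13 would be heated together at high concentration (xylene, 120–140 °C) in the intermolecular inverse-demand cycloaddition/decarboxylation of a 2-oxopyran-3-carboxylate with an electron-rich alkyne. This is the known parent reaction and needs no strained ester conformer; polar matching (prenyl-bearing ynol ether carbon to pyranone C6) should give the diaryl ether allyl benzoate F1. Pd(PPh3)4 with potassium 2-ethylhexanoate would free the potassium carboxylate F2, Bu4NF buffered with AcOH would remove the silyl group to give the hydroxy acid F3, and carbodiimide lactonisation (EDC·HCl, DMAP, high dilution), the classical closure of depsidone seco acids, would give 25.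

Step 10. The alcohol may attack the lactone carbonyl instead of C6, leading to ring opening and reclosure to the isomeric 5-carboxylate or to open-chain esters, or the 4-alkoxy group may be exchanged. Fallback, from 18, returning at 20: alcohol 18 would be heated with 2,2-dimethyl-1,3-dioxane-4,6-dione (toluene, 100 °C) to give the malonic half ester F4. F4 would C-acylate a second equivalent of the dioxanedione (DCC, DMAP, CH2Cl2) to give the acyl dioxanedione F5 (enol form), and O-alkylation of the enol with MOMCl/i-Pr2NEt would give the alkylidene dioxanedione F6. K2CO3 in MeCN should then form the ester dienolate, whose oxygen attacks the cis ring carbonyl; loss of acetone would give carboxylate 20 directly. The C6–O bond is in place before the ring exists and the ring oxygen can only come from the 4-methoxybenzyl ester, so neither ring opening nor the 5-carboxylate isomer can arise.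

Step 12. Acylation of the doubly ortho-substituted phenoxide by the flanked acid chloride may be slow, so that the phenoxide adds to the ynol ether or to C6/C4 of the pyranone instead. Fallback, from 13 and 15, returning at 23: phenoxide 22, generated from 13 as in step 12, would be acylated by the unhindered and more reactive acid chloride 15 in the presence of i-Pr2NEt to give the 6-chloro-4-hydroxypyranone ester F7, kept as its ammonium salt so that the acidic enol never meets the ynol ether. It would be alkylated in the same flask with MOMCl to the chloro ester F8, and the chloride would be exchanged with 18 (i-Pr2NEt, CH2Cl2; no silver salt, which would activate the ynol ether) to reach 23. The pyranone is thus dressed after, not before, the hindered ester bond is made.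

Further compounds
F1 | step 13 | prop-2-en-1-yl 2-({5-[(tert-butyldimethylsilyl)oxy]-8-(methoxymethoxy)-2,2-dimethyl-2H-chromen-6-yl}oxy)-6-(methoxymethoxy)-4-[(4-methoxyphenyl)methoxy]-3-(3-methylbut-2-en-1-yl)benzoate | C=CCOC(=O)c1c(OCOC)cc(OCc2ccc(OC)cc2)c(CC=C(C)C)c1Oc1cc(OCOC)c2OC(C)(C)C=Cc2c1O[Si](C)(C)C(C)(C)C
F2 | step 13 | potassium 2-({5-[(tert-butyldimethylsilyl)oxy]-8-(methoxymethoxy)-2,2-dimethyl-2H-chromen-6-yl}oxy)-6-(methoxymethoxy)-4-[(4-methoxyphenyl)methoxy]-3-(3-methylbut-2-en-1-yl)benzoate | [K+].[O-]C(=O)c1c(OCOC)cc(OCc2ccc(OC)cc2)c(CC=C(C)C)c1Oc1cc(OCOC)c2OC(C)(C)C=Cc2c1O[Si](C)(C)C(C)(C)C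
F3 | step 13 | 2-{[5-hydroxy-8-(methoxymethoxy)-2,2-dimethyl-2H-chromen-6-yl]oxy}-6-(methoxymethoxy)-4-[(4-methoxyphenyl)methoxy]-3-(3-methylbut-2-en-1-yl)benzoic acid | OC(=O)c1c(OCOC)cc(OCc2ccc(OC)cc2)c(CC=C(C)C)c1Oc1cc(OCOC)c2OC(C)(C)C=Cc2c1O
F4 | step 10 | 3-[(4-methoxyphenyl)methoxy]-3-oxopropanoic acid | COc1ccc(COC(=O)CC(=O)O)cc1
F5 | step 10 | 5-{1-hydroxy-3-[(4-methoxyphenyl)methoxy]-3-oxopropylidene}-2,2-dimethyl-1,3-dioxane-4,6-dione | COc1ccc(COC(=O)CC(O)=C2C(=O)OC(C)(C)OC2=O)cc1
F6 | step 10 | 5-{1-(methoxymethoxy)-3-[(4-methoxyphenyl)methoxy]-3-oxopropylidene}-2,2-dimethyl-1,3-dioxane-4,6-dione | COc1ccc(COC(=O)CC(OCOC)=C2C(=O)OC(C)(C)OC2=O)cc1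
F7 | step 12 | 8-(methoxymethoxy)-2,2-dimethyl-6-[(5-methylhex-4-en-1-yn-1-yl)oxy]-2H-chromen-5-yl 6-chloro-4-hydroxy-2-oxo-2H-pyran-3-carboxylate | O=C(Oc1c(OC#CCC=C(C)C)cc(OCOC)c2OC(C)(C)C=Cc12)C1=C(O)C=C(Cl)OC1=O
F8 | step 12 | 8-(methoxymethoxy)-2,2-dimethyl-6-[(5-methylhex-4-en-1-yn-1-yl)oxy]-2H-chromen-5-yl 6-chloro-4-(methoxymethoxy)-2-oxo-2H-pyran-3-carboxylate | O=C(Oc1c(OC#CCC=C(C)C)cc(OCOC)c2OC(C)(C)C=Cc12)C1=C(OCOC)C=C(Cl)OC1=O
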